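The numbers in the tables come from a simulation on assumed constants; noise was put on by code.

12.1 mM was the number I carried to this flask: the crossover concentration, the c(substrate) at which substrate disappears without giving product as fast as it turns into product.

| flask | substrate | acid | remark | time |
|---|---|---|---|---|
| teal | 21 mM | 0.096 mM | run made earlier |  |
| ochre | 48 mM | 0.096 mM | run made earlier |  |
| flask | 32 mM | 0.0960 mM |  | 8.0 h |

| run | time / h | substrate / % | product / % |
|---|---|---|---|
| teal | 1.50 | 54.2 | 16.1 |
| teal | 3.00 | 33.7 | 29.1 |
| teal | 5.00 | 21.8 | 37.1 |
| teal | 6.00 | 18.3 | 40.7 |
| teal | 8.00 | 12.0 | 46.6 |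
| ochre | 0.667 | 62.2 | 9.5 |
| ochre | 1.33 | 42.4 | 14.7 |
| ochre | 2.50 | 25.5 | 21.9 |
| ochre | 4.00 | 15.8 | 26.4 |
| ochre | 8.00 | 7.7 | 33.9 |

(standard deviation of a reading: 1 percentage point)

- part of the substrate that has reacted at 8.0 h
- pH of the solution at 8.0 h

- acid is the free proton; pH is minus the decimal logarithm of its molar concentration
- the numbers in the tables scatter by 1 percentage point (one standard deviation)

I read it from the ochre run between 1.33 h and 2.50 h, where substrate fell by 17 percentage points, product rose by 7.2 points and mean c(substrate) was 16.3 mM. I treated product as a pseudo-first-order step and the missing substrate as second order, so the missing share over the product gain equals c(substrate) over the crossover. The teal run, read the same way between 1.50 h and 3.00 h, gives 16.0 mM, so the crossover is a rough reading under the scatter of the tables, and I carried the ochre value on.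

The same ochre window gave a product time, the substrate present over its rate of turning into product, of 5.52 h. The matching loss time for the missing substrate, reckoned at this flask's charged c(substrate), was 2.09 h. Their ratio is 2.64, so the flask starts by losing substrate faster than it makes product. Integrating both paths together, I expected 92.2% reacted, above the forecast.

The forecast gave 90.7% and pH 4.02, holding that “the acid behaves as an unchanged catalyst”.

The flask gave 91.3% reacted and pH 3.83.

    substrate + acid → weak acid + acid + product (k = 0.301 /M/s)
    weak acid ⇌ conjugate base + acid, settled at all times (K = 1.60 × 10⁻⁵ M)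
    substrate → weak acid + product (k = 9.93 × 10⁻⁸ /s)
    crystals ⇌ weak acid, rate k4*(cs4 - [weak acid]) while solid is left; crystals form when [weak acid] > cs4 (solubility = 0.430 mM, k = 0.00421 /s)
    2 substrate → homo dimer (k = 0.00205 /M/s)

At 8.00 h the flask held acid at 152% of its own charge. At 8.00 h this flask held 2.79 mM, so the crossover predicts 4.34 for substrate used by the acid step over substrate lost to homo dimer, and the flask gives 3.9.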